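## Retrosynthetic overview
1. 17 ⇒ 16: break C13–O9. The spiro-tetrahydrofuran and the 2,3-dihydrofuran both arise in the last step, by light-driven dearomative cycloisomerisation of a 9α-hydroxy furan.
2. 16 ⇒ 14 + 15: break C12–C13 (sp3–sp2 photoredox/nickel cross-electrophile coupling). The furan ring is bought.
3. 14 ⇒ 10: 7β-OAc and 8β-OH come from a Woodward cis-hydroxylation of the Δ7 alkene, followed by oxidation at C6.
4. 10 ⇒ 8: C6–O and C9–O come from a photochemical singlet-oxygen [4+2] on the ring-B 6,8-diene, then O–O cleavage.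
5. 8 ⇒ 1: rings A and B with C5 and C10 are bought in (+)-sclareolide. The lactone is opened, C12 becomes the bromide, and C7 oxidation followed by triflate reduction gives the diene.

Assumption: labdane numbering (C1–C20) and α/β descriptors are used throughout, and every decalin keeps the 5α-H/10β-CH3 trans fusion of sclareolide.

## Route

Step 1
Reactants: 1 (+)-sclareolide
Product: 2 methyl 13,14,15,16-tetranorlabd-8-en-12-oate
Conditions: conc. H2SO4, MeOH, reflux
Reagents that add atoms: methanol, CO
Why: Acid-catalysed E1 opening of the tertiary lactone C8–O bond with Fischer esterification, while acid equilibration drains the alkene isomers into the tetrasubstituted Δ8(9) position; C8 and C9 become sp2 and the bought C5 and C10 are untouched.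

Step 2
Reactants: 2 methyl 13,14,15,16-tetranorlabd-8-en-12-oate
Product: 3 13,14,15,16-tetranorlabd-8-en-12-ol
Conditions: LiAlH4, THF, 0 °C
Reagents that add atoms: none
Why: Standard hydride reduction of an ester to the primary alcohol; the isolated tetrasubstituted alkene is inert.

Step 3
Reactants: 3 13,14,15,16-tetranorlabd-8-en-12-ol
Product: 4 12-bromo-13,14,15,16-tetranorlabd-8-ene
Conditions: CBr4, PPh3, CH2Cl2, 0 °C
Reagents that add atoms: carbon tetrabromide, BrC(Br)(Br)Br
Why: Appel reaction, an SN2 displacement at the unhindered primary carbon under neutral conditions that do not move the alkene.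

Step 4
Reactants: 4 12-bromo-13,14,15,16-tetranorlabd-8-ene
Product: 5 12-bromo-13,14,15,16-tetranorlabd-8-en-7-one
Conditions: CrO3, 3,5-dimethylpyrazole, CH2Cl2, −20 °C
Reagents that add atoms: chromium trioxide, O=[Cr](=O)=O
Why: Chromium(VI) allylic oxidation attacks the ring methylene C7, whose axial C–H is aligned with the π bond, rather than C11 (deactivated by the β-bromide) or the C17 methyl, as is usual for Δ8-drimenes.

Step 5
Reactants: 5 12-bromo-13,14,15,16-tetranorlabd-8-en-7-one
Product: 7 12-bromo-13,14,15,16-tetranorlabda-6,8-dien-7-yl triflate, via potassium dienolate 6 (not isolated)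
Conditions: KHMDS, THF, −78 °C (inverse addition); then PhNTf2, −78 → 0 °C
Reagents that add atoms: N-phenylbis(trifluoromethanesulfonimide), O=S(=O)(N(c1ccccc1)S(=O)(=O)C(F)(F)F)C(F)(F)F
Why: Kinetic α′-deprotonation of the enone at C6 (cross-conjugated enolate) followed by O-triflation fixes the second double bond at C6–C7 regiospecifically; cold inverse addition avoids the γ-(C11) enolate, which would expel bromide.

Step 6
Reactants: 7 12-bromo-13,14,15,16-tetranorlabda-6,8-dien-7-yl triflate
Product: 8 12-bromo-13,14,15,16-tetranorlabda-6,8-diene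
Conditions: Pd(OAc)2 (5 mol %), dppp, Et3SiH, DMF, 60 °C
Reagents that add atoms: none
Why: Palladium-catalysed silane reduction of an enol triflate replaces OTf by H without moving either double bond, and this catalyst does not insert into the unactivated primary C–Br bond.

Step 7
Reactants: 8 12-bromo-13,14,15,16-tetranorlabda-6,8-diene
Product: 10 12-bromo-13,14,15,16-tetranorlabd-7-ene-6α,9α-diol, via endoperoxide 9 (not isolated)
Conditions: O2, TPP (0.5 mol %), hν (white LED), CH2Cl2, −20 °C; then Zn, AcOH, 0 °C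
Reagents that add atoms: dioxygen, O=O
Why: Photosensitised singlet oxygen adds in a suprafacial [4+2] cycloaddition to the s-cis homoannular diene from the α face, opposite the axial C10 and C4β methyls, which sets C6 and C9 together; Zn/AcOH then cleaves only the O–O bond with retention.

Step 8
Reactants: 10 12-bromo-13,14,15,16-tetranorlabd-7-ene-6α,9α-diol
Product: 13 7β-acetoxy-12-bromo-13,14,15,16-tetranorlabdane-6α,8β,9α-triol, via trans-iodoacetate 11 (not isolated), via acetoxonium acetate 12 (not isolated)
Conditions: I2, AgOAc (2.1 equiv), AcOH, dark, rt; then H2O, 60 °C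
Reagents that add atoms: silver acetate, CC(=O)[O-].[Ag+]; water, O
Why: Woodward cis-hydroxylation, in which the α-face iodonium is opened trans-diaxially by acetate at tertiary C8 from the β face (11), the neighbouring acetate displaces the axial 7α-iodide from behind with silver assistance (12), and water opens the acetoxonium with the acetyl settling on the secondary O7, so both new C–O bonds are β, on the face that osmylation would not reach.

Step 9
Reactants: 13 7β-acetoxy-12-bromo-13,14,15,16-tetranorlabdane-6α,8β,9α-triol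
Product: 14 7β-acetoxy-12-bromo-8β,9α-dihydroxy-13,14,15,16-tetranorlabdan-6-one
Conditions: DMP, CH2Cl2, 0 °C → rt
Reagents that add atoms: none
Why: Dess–Martin oxidation touches only the single secondary alcohol; the two tertiary alcohols, the acetate and the bromide are inert, and the flanking C5 and C7 already hold their stable (trans-fused, equatorial) configurations.

Step 10
Reactants: 14 7β-acetoxy-12-bromo-8β,9α-dihydroxy-13,14,15,16-tetranorlabdan-6-one, 15 3-bromofuran
Product: 16 7β-acetoxy-15,16-epoxy-8β,9α-dihydroxylabda-13(16),14-dien-6-one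
Conditions: Ir[dF(CF3)ppy]2(dtbbpy)PF6 (1 mol %), NiCl2·glyme/dtbbpy (5 mol %), (TMS)3SiH, Na2CO3, DME, blue LED, rt
Reagents that add atoms: 3-bromofuran (15), Brc1ccoc1
Why: Silyl-radical nickel/photoredox cross-electrophile coupling, in which (TMS)3Si• abstracts bromine from the primary bromide, the C12 radical is captured by the furyl–nickel species from 15, and reductive elimination forms C12–C13; the ketone, acetate and tertiary alcohols are tolerated and no stereocentre is touched.

Step 11
Reactants: 16 7β-acetoxy-15,16-epoxy-8β,9α-dihydroxylabda-13(16),14-dien-6-one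
Product: 17 (13S)-7β-acetoxy-9α,13:15,16-diepoxy-8β-hydroxylabd-14-en-6-one
Conditions: fac-Ir(ppy)3 (1 mol %), achiral Co(II) salen from 3,5-di-tert-butylsalicylaldehyde and 2,3-dimethylbutane-2,3-diamine (5 mol %), 2,4,6-collidinium triflate/2,4,6-collidine (20 mol % each), 4 Å MS, MeCN–PhCF3, 450 nm LED, 0 °C; Et3N-deactivated silica
Reagents that add atoms: none
Why: Proposed new method: a light-driven, redox-neutral dearomative Markovnikov hydroalkoxylation of a furan, in which excited Ir(ppy)3 reduces Co(II) to Co(I), collidinium protonates it to Co(III)–H, hydrogen-atom transfer puts H• on the furan α-carbon C16 to give the tertiary, allylic, oxygen-conjugated C13 radical, Ir(IV) oxidises the derived organocobalt to a Co(IV)/2H-furanium species, and the axial 9α-OH traps C13 in a 5-exo closure (faster than six-ring closure by the hindered 8β-OH) before proton loss can restore the furan, the collidine buffer being too weakly acidic to re-ionise the product, so photon energy pays for the uphill isomerisation; C9 is retained and C13 is set by substrate control, because the closure that turns the out-of-plane C16H2 toward C1 and the flat C14–H edge toward the C17 methyl (tilted to the α face by the 8β-OH/C20 syn-axial contact) is the less crowded one and gives 13S; the closest known reaction type is the photoredox/cobalt/Brønsted-acid MHAT radical-polar-crossover hydroalkoxylation of unactivated alkenes, which has not been shown on an aromatic furan C=C bond.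

## Compound list
1 | (+)-sclareolide (8α,12-lactone; 9α-H, 8β-CH3) | C1C[C@H]2C(C)(C)CCC[C@]2(C)[C@H]3CC(=O)O[C@]13C | starting material
2 | methyl 13,14,15,16-tetranorlabd-8-en-12-oate | C1C[C@H]2C(C)(C)CCC[C@]2(C)C(CC(=O)OC)=C1C | intermediate
3 | 13,14,15,16-tetranorlabd-8-en-12-ol | C1C[C@H]2C(C)(C)CCC[C@]2(C)C(CCO)=C1C | intermediate
4 | 12-bromo-13,14,15,16-tetranorlabd-8-ene | C1C[C@H]2C(C)(C)CCC[C@]2(C)C(CCBr)=C1C | intermediate
5 | 12-bromo-13,14,15,16-tetranorlabd-8-en-7-one | O=C1C[C@H]2C(C)(C)CCC[C@]2(C)C(CCBr)=C1C | intermediate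
6 | potassium 12-bromo-13,14,15,16-tetranorlabda-6,8-dien-7-olate | [K+].[O-]C1=C[C@H]2C(C)(C)CCC[C@]2(C)C(CCBr)=C1C | intermediate
7 | 12-bromo-13,14,15,16-tetranorlabda-6,8-dien-7-yl triflate | O=S(=O)(OC1=C[C@H]2C(C)(C)CCC[C@]2(C)C(CCBr)=C1C)C(F)(F)F | intermediate
8 | 12-bromo-13,14,15,16-tetranorlabda-6,8-diene | C1=C[C@H]2C(C)(C)CCC[C@]2(C)C(CCBr)=C1C | intermediate
9 | 12-bromo-6α,9α-epidioxy-13,14,15,16-tetranorlabd-7-ene | C1[C@H]3[C@H]2C(C)(C)CCC[C@]2(C)[C@](CCBr)(OO3)C(C)=1 | intermediate
10 | 12-bromo-13,14,15,16-tetranorlabd-7-ene-6α,9α-diol | C1[C@H](O)[C@H]2C(C)(C)CCC[C@]2(C)[C@](CCBr)(O)C(C)=1 | intermediate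
11 | 8β-acetoxy-12-bromo-7α-iodo-13,14,15,16-tetranorlabdane-6α,9α-diol | I[C@@H]1[C@H](O)[C@H]2C(C)(C)CCC[C@]2(C)[C@](CCBr)(O)[C@@]1(C)OC(C)=O | intermediate
12 | 7β,8β-(2-methyl-1,3-dioxolan-2-ylium) acetate of the 12-bromo-6α,9α-diol | CC1=[O+][C@H]2[C@H](O)[C@H]3C(C)(C)CCC[C@]3(C)[C@](CCBr)(O)[C@@]2(C)O1.CC(=O)[O-] | intermediate
13 | 7β-acetoxy-12-bromo-13,14,15,16-tetranorlabdane-6α,8β,9α-triol | CC(=O)O[C@H]1[C@H](O)[C@H]2C(C)(C)CCC[C@]2(C)[C@](CCBr)(O)[C@@]1(C)O | intermediate
14 | 7β-acetoxy-12-bromo-8β,9α-dihydroxy-13,14,15,16-tetranorlabdan-6-one | CC(=O)O[C@H]1C(=O)[C@H]2C(C)(C)CCC[C@]2(C)[C@](CCBr)(O)[C@@]1(C)O | intermediate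
15 | 3-bromofuran | Brc1ccoc1 | starting material
16 | 7β-acetoxy-15,16-epoxy-8β,9α-dihydroxylabda-13(16),14-dien-6-one | CC(=O)O[C@H]1C(=O)[C@H]2C(C)(C)CCC[C@]2(C)[C@](CCc2ccoc2)(O)[C@@]1(C)O | intermediate
17 | (13S)-7β-acetoxy-9α,13:15,16-diepoxy-8β-hydroxylabd-14-en-6-one (CNP0284584.1) | CC(=O)O[C@H]1C(=O)[C@H]2C(C)(C)CCC[C@]2(C)[C@@]2(CC[C@@]3(C=COC3)O2)[C@@]1(C)O | target

## Step count and risks
Total steps: 11. Longest linear sequence: 11 (1 → 17).

**Step 11 (the proposed new reaction).**
- Hydrogen-atom transfer to an aromatic furan may be slow, or may go to C15 instead of C16.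
- The enol ether product is itself a good hydrogen-atom acceptor and is acid-labile.
- The two sides of the spiro centre (C1 versus C17) are sterically similar, so selectivity at C13 may be only modest. The 13-epimer would be separated and returned to 16 with a trace of acid.
- The fallback uses known chemistry, sets out from 14 and returns at 17. Bromide 14 is joined by nickel-catalysed cross-electrophile coupling to 3-bromo-2,5-dihydrofuran in place of 15, giving the 2,5-dihydrofuran-3-yl diol F1. PhSeCl with 2,6-lutidine at −78 °C then effects anti selenoetherification, with the 9α-OH going to tertiary C13 and selenium to C14, to give the 14-phenylselanyl spiro bis-ether F2. One equivalent of mCPBA at −78 °C makes the selenoxide F3. On warming with iPr2NEt this undergoes syn elimination toward C15, the only β-carbon that bears hydrogen, and delivers 17.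

**Step 8 (Woodward cis-hydroxylation).**
- Acetate must attack a tertiary carbon flanked by the C9 carbinol and syn-axial to C20.
- Hypoiodite chemistry of the free alcohols is possible.
- Silver may solvolyse the primary bromide.
- The acetyl group may spread over O6, O7 and O8.
- The fallback replaces the halonium/neighbouring-group logic by epoxide opening plus inversion. It sets out from 10 and returns at 14. mCPBA epoxidises syn to both allylic hydroxyls to give the 7α,8α-epoxy diol F4. DMP gives the epoxy ketone F5. Dilute HClO4 in aqueous THF opens F5 at tertiary C8 with inversion to give the 7α,8β,9α-trihydroxy ketone F6. A Mitsunobu reaction with acetic acid then inverts the axial 7α-carbinol and gives 14 directly.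

**Step 5 (kinetic dienyl triflate formation).**
- If γ-deprotonation at C11 competes, bromide is lost by E1cB elimination.
- The axial 6β-H is shielded by two syn-axial methyls.
- The fallback changes to hydrazone chemistry on a halide-free series. It sets out from 3 and returns at 8. TBSCl/imidazole gives the silyl ether F7. CrO3·3,5-dimethylpyrazole gives the enone F8. TsNHNH2 gives the tosylhydrazone F9. A Shapiro reaction (MeLi, TMEDA, Et2O) gives the silyl-protected 6,8-diene F10 regiospecifically. TBAF frees the dienol F11, and Appel bromination gives 8.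

## Further compounds
F1 | step 11 | 7β-acetoxy-15,16-epoxy-8β,9α-dihydroxylabd-13-en-6-one | CC(=O)O[C@H]1C(=O)[C@H]2C(C)(C)CCC[C@]2(C)[C@](CCC2=CCOC2)(O)[C@@]1(C)O
F2 | step 11 | 7β-acetoxy-9α,13:15,16-diepoxy-8β-hydroxy-14-(phenylselanyl)labdan-6-one (Se trans to O9) | CC(=O)O[C@H]1C(=O)[C@H]2C(C)(C)CCC[C@]2(C)[C@@]2(CC[C@@]3([C@H]([Se]c4ccccc4)COC3)O2)[C@@]1(C)O
F3 | step 11 | selenoxide of F2 | CC(=O)O[C@H]1C(=O)[C@H]2C(C)(C)CCC[C@]2(C)[C@@]2(CC[C@@]3([C@H]([Se](=O)c4ccccc4)COC3)O2)[C@@]1(C)O
F4 | step 8 | 12-bromo-7α,8α-epoxy-13,14,15,16-tetranorlabdane-6α,9α-diol | O1[C@@H]2[C@H](O)[C@H]3C(C)(C)CCC[C@]3(C)[C@](CCBr)(O)[C@]12C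
F5 | step 8 | 12-bromo-7α,8α-epoxy-9α-hydroxy-13,14,15,16-tetranorlabdan-6-one | O1[C@@H]2C(=O)[C@H]3C(C)(C)CCC[C@]3(C)[C@](CCBr)(O)[C@]12C
F6 | step 8 | 12-bromo-7α,8β,9α-trihydroxy-13,14,15,16-tetranorlabdan-6-one | O[C@@H]1C(=O)[C@H]2C(C)(C)CCC[C@]2(C)[C@](CCBr)(O)[C@@]1(C)O
F7 | step 5 | 12-(tert-butyldimethylsilyloxy)-13,14,15,16-tetranorlabd-8-ene | C1C[C@H]2C(C)(C)CCC[C@]2(C)C(CCO[Si](C)(C)C(C)(C)C)=C1C
F8 | step 5 | 12-(tert-butyldimethylsilyloxy)-13,14,15,16-tetranorlabd-8-en-7-one | O=C1C[C@H]2C(C)(C)CCC[C@]2(C)C(CCO[Si](C)(C)C(C)(C)C)=C1C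
F9 | step 5 | tosylhydrazone of F8 | Cc1ccc(cc1)S(=O)(=O)NN=C1C[C@H]2C(C)(C)CCC[C@]2(C)C(CCO[Si](C)(C)C(C)(C)C)=C1C
F10 | step 5 | 12-(tert-butyldimethylsilyloxy)-13,14,15,16-tetranorlabda-6,8-diene | C1=C[C@H]2C(C)(C)CCC[C@]2(C)C(CCO[Si](C)(C)C(C)(C)C)=C1C
F11 | step 5 | 13,14,15,16-tetranorlabda-6,8-dien-12-ol | C1=C[C@H]2C(C)(C)CCC[C@]2(C)C(CCO)=C1C
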